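The route rests on cutting the C2–C3 bond of ring C. The feature exploited is that C2 carries both O1 and ring B, so it can be traced back to the OCH2 carbon of an O1 benzyl ether. C3 and C4 then form a diazomethyl ketone on C4a of ring A. A chiral dirhodium carboxylate converts the diazo carbon into a carbenoid that inserts into one of the two enantiotopic benzylic C–H bonds. This single operation makes C2–C3, closes ring C and sets C2. The precursor is a phloroacetophenone-derived diazoketone with O1 benzylated, O5 and O7 as TIPS ethers, and the bis-TBS catechol benzyl group on C6.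

Key step: step 10

In step 10, whichever enantiomer of Rh2(PTTL)4 delivers 2S on this substrate is taken. The first run shows the sense of induction.

Numbering and abbreviations: flavanone numbering (O1, C2–C4, C4a, C5–C8, C8a) is also used for the open-chain precursors. Ring A is the fused arene, ring B the phenyl, ring C the pyranone and ring D the catechol. TBS = tert-butyldimethylsilyl, TIPS = triisopropylsilyl, Ms = methanesulfonyl, NIS = N-iodosuccinimide, DIAD = diisopropyl azodicarboxylate, SPhos = 2-dicyclohexylphosphino-2',6'-dimethoxybiphenyl, p-ABSA = 4-acetamidobenzenesulfonyl azide.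

Step 1
Reactants: 1 2,3-dihydroxybenzaldehyde
Product: 2 2,3-bis(tert-butyldimethylsilyloxy)benzaldehyde
Conditions: TBSCl (2.5 equiv), imidazole, DMF, rt
Reagents that add atoms: tert-butyldimethylsilyl chloride, CC(C)(C)[Si](C)(C)Cl
Why: Imidazole-promoted O-silylation caps both catechol oxygens, and the excess of reagent overcomes the hydrogen bond between the 2-OH and the aldehyde.

Step 2
Reactants: 2 2,3-bis(tert-butyldimethylsilyloxy)benzaldehyde
Product: 3 [2,3-bis(tert-butyldimethylsilyloxy)phenyl]methanol
Conditions: i-Bu2AlH, CH2Cl2, −78 °C; aq. potassium sodium tartrate (KNaC4H4O6)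
Reagents that add atoms: none
Why: Hydride reduction of the aldehyde at low temperature passes through an aluminium alkoxide that is too weakly nucleophilic to pull the neighbouring aryl TBS group onto the benzylic oxygen.

Step 3
Reactants: 3 [2,3-bis(tert-butyldimethylsilyloxy)phenyl]methanol
Product: 5 1-(chloromethyl)-2,3-bis(tert-butyldimethylsilyloxy)benzene, via benzylic mesylate 4 (not isolated)
Conditions: MsCl, Et3N, LiCl, THF, 0 °C → rt
Reagents that add atoms: methanesulfonyl chloride, CS(=O)(=O)Cl (kept only in 4); lithium chloride, [Li+].[Cl-]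
Why: Mesylation followed by SN2 displacement with chloride in the same flask converts the benzylic alcohol without acid, so the aryl silyl ethers stay in place.

Step 4
Reactants: 6 2',4',6'-trihydroxyacetophenone (anhydrous)
Product: 7 1-[2,6-dihydroxy-4-(triisopropylsilyloxy)phenyl]ethanone
Conditions: TIPSCl (1.05 equiv), imidazole, DMF, 0 °C
Reagents that add atoms: triisopropylsilyl chloride, CC(C)[Si](Cl)(C(C)C)C(C)C
Why: This is a regioselective O-silylation, because the 4-OH is the most acidic hydroxyl and the only one not hydrogen-bonded to the carbonyl, so one equivalent of the bulky chloride reacts there.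

Step 5
Reactants: 7 1-[2,6-dihydroxy-4-(triisopropylsilyloxy)phenyl]ethanone; 8 benzyl alcohol
Product: 9 1-[2-(benzyloxy)-6-hydroxy-4-(triisopropylsilyloxy)phenyl]ethanone
Conditions: PPh3, DIAD, THF, 0 °C → rt
Reagents that add atoms: none
Why: The Mitsunobu etherification runs under neutral conditions that spare the aryl silyl ether, the two ortho hydroxyls are equivalent so no regiochemical question arises, and the remaining OH is locked in a chelate that resists a second alkylation.

Step 6
Reactants: 9 1-[2-(benzyloxy)-6-hydroxy-4-(triisopropylsilyloxy)phenyl]ethanone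
Product: 10 1-[6-(benzyloxy)-2-hydroxy-3-iodo-4-(triisopropylsilyloxy)phenyl]ethanone
Conditions: NIS (1.0 equiv), CF3CO2H (10 mol %), MeCN, 0 °C
Reagents that add atoms: N-iodosuccinimide, O=C1CCC(=O)N1I
Why: Electrophilic aromatic iodination goes to the carbon ortho to the chelated free OH, as is known for 2-hydroxy-4,6-dialkoxyacetophenones, and this carbon (the future C6) is also the less hindered one because it sits next to OH and not OBn.

Step 7
Reactants: 10 1-[6-(benzyloxy)-2-hydroxy-3-iodo-4-(triisopropylsilyloxy)phenyl]ethanone; 5 1-(chloromethyl)-2,3-bis(tert-butyldimethylsilyloxy)benzene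
Product: 12 1-{6-(benzyloxy)-3-[2,3-bis(tert-butyldimethylsilyloxy)benzyl]-2-hydroxy-4-(triisopropylsilyloxy)phenyl}ethanone, via benzylzinc chloride 11 (not isolated)
Conditions: 5, Zn dust, LiCl, THF, 25 °C; then added slowly (1.5 equiv) to 10, Pd(OAc)2 (2 mol %), SPhos (4 mol %), THF, 25 → 50 °C
Reagents that add atoms: zinc, [Zn] (kept only in 11)
Why: LiCl-assisted zinc insertion into the benzylic chloride is followed by Negishi cross-coupling with a catalyst system known to accept di-ortho-substituted aryl iodides, to leave ketones alone and to tolerate a free OH group when the zinc reagent is added slowly.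

Step 8
Reactants: 12 1-{6-(benzyloxy)-3-[2,3-bis(tert-butyldimethylsilyloxy)benzyl]-2-hydroxy-4-(triisopropylsilyloxy)phenyl}ethanone
Product: 13 1-{6-(benzyloxy)-3-[2,3-bis(tert-butyldimethylsilyloxy)benzyl]-2,4-bis(triisopropylsilyloxy)phenyl}ethanone
Conditions: TIPSOTf (1.5 equiv), 2,6-lutidine, CH2Cl2, 0 °C → rt
Reagents that add atoms: triisopropylsilyl trifluoromethanesulfonate, CC(C)[Si](OS(=O)(=O)C(F)(F)F)(C(C)C)C(C)C
Why: O-silylation with the silyl triflate is forceful enough for a chelated phenol flanked on both sides, while 2,6-lutidine is too weak a base to turn the methyl ketone into its silyl enol ether.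

Step 9
Reactants: 13 1-{6-(benzyloxy)-3-[2,3-bis(tert-butyldimethylsilyloxy)benzyl]-2,4-bis(triisopropylsilyloxy)phenyl}ethanone
Product: 15 1-{6-(benzyloxy)-3-[2,3-bis(tert-butyldimethylsilyloxy)benzyl]-2,4-bis(triisopropylsilyloxy)phenyl}-2-diazoethanone, via trifluoroacetyl diketone 14 (not isolated)
Conditions: LiN(SiMe3)2, THF, −78 °C; CF3CO2CH2CF3, −78 °C, 10 min; dilute aq. HCl work-up; crude 14, p-ABSA, Et3N, H2O (1 equiv), MeCN, rt
Reagents that add atoms: 2,2,2-trifluoroethyl trifluoroacetate, O=C(OCC(F)(F)F)C(F)(F)F (kept only in 14); 4-acetamidobenzenesulfonyl azide, CC(=O)Nc1ccc(cc1)S(=O)(=O)N=[N+]=[N-]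
Why: In this detrifluoroacetylative variant of the Regitz diazo transfer, the methyl group is activated as a 1,3-diketone and the trifluoroacetyl group leaves on the sulfonamide nitrogen, so C3 and C4 come from the acetyl group and no acid chloride, diazomethane or aryllithium next to a silyl ether is needed.

Step 10
Reactants: 15 1-{6-(benzyloxy)-3-[2,3-bis(tert-butyldimethylsilyloxy)benzyl]-2,4-bis(triisopropylsilyloxy)phenyl}-2-diazoethanone
Product: 16 (2S)-6-[2,3-bis(tert-butyldimethylsilyloxy)benzyl]-2-phenyl-5,7-bis(triisopropylsilyloxy)chroman-4-one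
Conditions: the appropriate enantiomer of dirhodium tetrakis[N-phthaloyl-tert-leucinate], Rh2(PTTL)4 (2 mol %), 4 Å MS, CH2Cl2 (0.01 M), 15 added over 2 h, 0 °C → rt
Reagents that add atoms: none
Why: The catalyst, in which each rhodium is divalent, expels N2 from 15, and the electrophilic carbenoid at C3 takes up one benzylic C–H bond of the O1–CH2Ph group in a concerted, asynchronous three-centre insertion that forms C2–C3. The closest known reaction type is the chiral dirhodium tetracarboxylate-catalysed C–H insertion of 2-alkoxyaryl diazoketones next to the ether oxygen, which gives 2-substituted chroman-4-ones. Ring C closes as a six-membered ring by 1,6-insertion, because the atom in the usually preferred 1,5-position is O1 and carries no hydrogen. C2 is set under catalyst control: the phthalimide-walled pocket of the tert-leucinate ligands tells the two enantiotopic hydrogens apart, and replacement of the pro-S hydrogen with retention gives 2S. The step needs chemoselectivity for C–H insertion over attack of O1 on the carbenoid (oxonium ylide, then Stevens 1,2-shift of benzyl) and over Buchner addition to ring B; this is helped by the double activation of the C–H bond by O1 and phenyl, by the poor nucleophilicity of the aryl ether oxygen, and by the known leaning of dirhodium carboxylates, unlike copper catalysts, towards insertion next to ether oxygen. Site selectivity is built into 15, since O5 carries TIPS, whose nearest C–H bond is an unactivated methine in the 1,7-position and whose bulk both shields O5 and turns the carbenoid carbon towards the O1 side.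

Step 11
Reactants: 16 (2S)-6-[2,3-bis(tert-butyldimethylsilyloxy)benzyl]-2-phenyl-5,7-bis(triisopropylsilyloxy)chroman-4-one
Product: 17 (2S)-6-(2,3-dihydroxybenzyl)-5,7-dihydroxy-2-phenylchroman-4-one (CNP0348560.1)
Conditions: HF·pyridine, pyridine, THF, 0 °C → rt
Reagents that add atoms: none
Why: Fluoride-driven desilylation in an acidic medium cleaves all four aryl silyl ethers without forming the phenoxide or enolate that would open ring C by a retro-oxa-Michael reaction, so the 2S configuration is kept.

Compound list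
1 | 2,3-dihydroxybenzaldehyde | O=Cc1cccc(O)c1O | starting material
2 | 2,3-bis(tert-butyldimethylsilyloxy)benzaldehyde | O=Cc1cccc(O[Si](C)(C)C(C)(C)C)c1O[Si](C)(C)C(C)(C)C | intermediate
3 | [2,3-bis(tert-butyldimethylsilyloxy)phenyl]methanol | OCc1cccc(O[Si](C)(C)C(C)(C)C)c1O[Si](C)(C)C(C)(C)C | intermediate
4 | 2,3-bis(tert-butyldimethylsilyloxy)benzyl methanesulfonate (not isolated) | CS(=O)(=O)OCc1cccc(O[Si](C)(C)C(C)(C)C)c1O[Si](C)(C)C(C)(C)C | intermediate
5 | 1-(chloromethyl)-2,3-bis(tert-butyldimethylsilyloxy)benzene | ClCc1cccc(O[Si](C)(C)C(C)(C)C)c1O[Si](C)(C)C(C)(C)C | intermediate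
6 | 2',4',6'-trihydroxyacetophenone | CC(=O)c1c(O)cc(O)cc1O | starting material
7 | 1-[2,6-dihydroxy-4-(triisopropylsilyloxy)phenyl]ethanone | CC(=O)c1c(O)cc(O[Si](C(C)C)(C(C)C)C(C)C)cc1O | intermediate
8 | benzyl alcohol | OCc1ccccc1 | starting material
9 | 1-[2-(benzyloxy)-6-hydroxy-4-(triisopropylsilyloxy)phenyl]ethanone | CC(=O)c1c(OCc2ccccc2)cc(O[Si](C(C)C)(C(C)C)C(C)C)cc1O | intermediate
10 | 1-[6-(benzyloxy)-2-hydroxy-3-iodo-4-(triisopropylsilyloxy)phenyl]ethanone | CC(=O)c1c(OCc2ccccc2)cc(O[Si](C(C)C)(C(C)C)C(C)C)c(I)c1O | intermediate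
11 | [2,3-bis(tert-butyldimethylsilyloxy)benzyl]zinc chloride (not isolated) | Cl[Zn]Cc1cccc(O[Si](C)(C)C(C)(C)C)c1O[Si](C)(C)C(C)(C)C | intermediate
12 | 1-{6-(benzyloxy)-3-[2,3-bis(tert-butyldimethylsilyloxy)benzyl]-2-hydroxy-4-(triisopropylsilyloxy)phenyl}ethanone | CC(=O)c1c(OCc2ccccc2)cc(O[Si](C(C)C)(C(C)C)C(C)C)c(Cc2cccc(O[Si](C)(C)C(C)(C)C)c2O[Si](C)(C)C(C)(C)C)c1O | intermediate
13 | 1-{6-(benzyloxy)-3-[2,3-bis(tert-butyldimethylsilyloxy)benzyl]-2,4-bis(triisopropylsilyloxy)phenyl}ethanone | CC(=O)c1c(OCc2ccccc2)cc(O[Si](C(C)C)(C(C)C)C(C)C)c(Cc2cccc(O[Si](C)(C)C(C)(C)C)c2O[Si](C)(C)C(C)(C)C)c1O[Si](C(C)C)(C(C)C)C(C)C | intermediate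
14 | 1-{6-(benzyloxy)-3-[2,3-bis(tert-butyldimethylsilyloxy)benzyl]-2,4-bis(triisopropylsilyloxy)phenyl}-4,4,4-trifluorobutane-1,3-dione (not isolated) | O=C(CC(=O)C(F)(F)F)c1c(OCc2ccccc2)cc(O[Si](C(C)C)(C(C)C)C(C)C)c(Cc2cccc(O[Si](C)(C)C(C)(C)C)c2O[Si](C)(C)C(C)(C)C)c1O[Si](C(C)C)(C(C)C)C(C)C | intermediate
15 | 1-{6-(benzyloxy)-3-[2,3-bis(tert-butyldimethylsilyloxy)benzyl]-2,4-bis(triisopropylsilyloxy)phenyl}-2-diazoethanone | [N-]=[N+]=CC(=O)c1c(OCc2ccccc2)cc(O[Si](C(C)C)(C(C)C)C(C)C)c(Cc2cccc(O[Si](C)(C)C(C)(C)C)c2O[Si](C)(C)C(C)(C)C)c1O[Si](C(C)C)(C(C)C)C(C)C | intermediate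
16 | (2S)-6-[2,3-bis(tert-butyldimethylsilyloxy)benzyl]-2-phenyl-5,7-bis(triisopropylsilyloxy)chroman-4-one | O=C1C[C@@H](c2ccccc2)Oc2cc(O[Si](C(C)C)(C(C)C)C(C)C)c(Cc3cccc(O[Si](C)(C)C(C)(C)C)c3O[Si](C)(C)C(C)(C)C)c(O[Si](C(C)C)(C(C)C)C(C)C)c21 | intermediate
17 | (2S)-6-(2,3-dihydroxybenzyl)-5,7-dihydroxy-2-phenylchroman-4-one | O=C1C[C@@H](c2ccccc2)Oc2cc(O)c(Cc3cccc(O)c3O)c(O)c21 | target

Total step count: 11. Longest linear sequence: 8 steps (steps 4 to 11, from 6). The ring D branch (steps 1 to 3) joins at step 7.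

Steps most likely to fail

Step 10. The carbenoid may be captured by the O1 lone pair, after which the benzyl group migrates to C3 and a five-membered ring results. Alternatively the two benzylic hydrogens may be told apart poorly, so that the enantiomeric purity is low. The fallback gives up the insertion and sets C2 by asymmetric conjugate arylation of a chromone, a known reaction type. It sets out from 13. Hydrogenolysis of the benzyl ether (H2, Pd/C, EtOAc) frees O1 and gives 1-{3-[2,3-bis(tert-butyldimethylsilyloxy)benzyl]-6-hydroxy-2,4-bis(triisopropylsilyloxy)phenyl}ethanone F1. Condensation with Me2NCH(OMe)2 (toluene, 90 °C) gives the enaminone (E)-1-{3-[2,3-bis(tert-butyldimethylsilyloxy)benzyl]-6-hydroxy-2,4-bis(triisopropylsilyloxy)phenyl}-3-(dimethylamino)prop-2-en-1-one F2. HCl in CH2Cl2 closes it, with loss of dimethylamine, to 6-[2,3-bis(tert-butyldimethylsilyloxy)benzyl]-5,7-bis(triisopropylsilyloxy)-4H-chromen-4-one F3. Phenylboronic acid is then added to C2 with Pd(OCOCF3)2 and the enantiomer of the t-BuPyOx ligand that delivers 2S (NH4PF6, H2O, ClCH2CH2Cl, 60 °C). The route is rejoined at 16.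

Step 9. The O5 silyl group may move onto the oxygen of the lithium enolate, or the crowded enolate may be acylated too slowly. The fallback avoids a stoichiometric metal enolate and uses diazo transfer to an enaminone with cleavage of the C=C bond. It sets out from 13. Heating with Me2NCH(OMe)2 (neat, 100 °C) gives (E)-1-{6-(benzyloxy)-3-[2,3-bis(tert-butyldimethylsilyloxy)benzyl]-2,4-bis(triisopropylsilyloxy)phenyl}-3-(dimethylamino)prop-2-en-1-one F4. Tosyl azide (CH2Cl2, rt) adds across the enamine double bond, and the triazoline breaks down to the diazoketone and a sulfonyl formamidine. The route is rejoined at 15.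

Step 7. The benzylzinc reagent may be protonated by the phenol, or oxidative addition and transmetalation at the crowded C–I bond may be slow enough that the iodide is merely reduced. The fallback forms the same bond without metal coupling partners, by Friedel–Crafts benzylation. It sets out from 9 and 3. With Sc(OTf)3 (10 mol %) in CH2Cl2/MeNO2 at rt, alcohol 3 ionises to the benzylic cation stabilised by its ortho silyloxy group. This cation attacks the ring A carbon ortho to the chelated OH, the same carbon that is iodinated in step 6. The route is rejoined at 12, and compounds 5, 10 and 11 are no longer needed.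

Further compounds
F1 | step 10 | 1-{3-[2,3-bis(tert-butyldimethylsilyloxy)benzyl]-6-hydroxy-2,4-bis(triisopropylsilyloxy)phenyl}ethanone | CC(=O)c1c(O)cc(O[Si](C(C)C)(C(C)C)C(C)C)c(Cc2cccc(O[Si](C)(C)C(C)(C)C)c2O[Si](C)(C)C(C)(C)C)c1O[Si](C(C)C)(C(C)C)C(C)C
F2 | step 10 | (E)-1-{3-[2,3-bis(tert-butyldimethylsilyloxy)benzyl]-6-hydroxy-2,4-bis(triisopropylsilyloxy)phenyl}-3-(dimethylamino)prop-2-en-1-one | CN(C)/C=C/C(=O)c1c(O)cc(O[Si](C(C)C)(C(C)C)C(C)C)c(Cc2cccc(O[Si](C)(C)C(C)(C)C)c2O[Si](C)(C)C(C)(C)C)c1O[Si](C(C)C)(C(C)C)C(C)C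
F3 | step 10 | 6-[2,3-bis(tert-butyldimethylsilyloxy)benzyl]-5,7-bis(triisopropylsilyloxy)-4H-chromen-4-one | O=c1ccoc2cc(O[Si](C(C)C)(C(C)C)C(C)C)c(Cc3cccc(O[Si](C)(C)C(C)(C)C)c3O[Si](C)(C)C(C)(C)C)c(O[Si](C(C)C)(C(C)C)C(C)C)c12
F4 | step 9 | (E)-1-{6-(benzyloxy)-3-[2,3-bis(tert-butyldimethylsilyloxy)benzyl]-2,4-bis(triisopropylsilyloxy)phenyl}-3-(dimethylamino)prop-2-en-1-one | CN(C)/C=C/C(=O)c1c(OCc2ccccc2)cc(O[Si](C(C)C)(C(C)C)C(C)C)c(Cc2cccc(O[Si](C)(C)C(C)(C)C)c2O[Si](C)(C)C(C)(C)C)c1O[Si](C(C)C)(C(C)C)C(C)C
F0 | step 7 | none | none
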